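**Retrosynthetic overview**
1. Ring A is numbered C1 (OMe), C2 (OH), C3 (O-aryl), C4–C6 (Br), and ring B is the 2,4-dibromophenyl group. The route rests on C2: its hydroxyl is a masked carbonyl between the two ether carbons. C2 can therefore be the sp carbon of a ketene, C3 the aryloxy-bearing ketene carbon, and C1 the methoxy-bearing end of a C4=C5–C6=C1 diene.
2. Disconnection 1: the three C–Br bonds at C4, C5 and C6, made by late electrophilic bromination of the trioxygenated phenol.
3. Disconnection 2 (key): the C1–C2 bond, made by 6π electrocyclization of the aryloxy dienylketene released from the 2-aryloxy-6-methoxyhexa-3,5-dienoic acid.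
4. Disconnection 3: the acid divides into methoxybutenyne (C4, C5, C6, C1), ethyl glyoxylate (C3, C2) and 2,4-dibromophenol. The crowded C3–O–aryl bond is made while C3 is still sp3.
5. Ring order: ring B is bought complete, and ring A is the only ring formed, in step 5.

Key step: step 5

Assumption: the commercial methoxybutenyne (aqueous methanol solution, mainly Z) is extracted, dried and distilled, and commercial polymeric ethyl glyoxylate in toluene is cracked by distillation just before use. All enol ethers are purified on triethylamine-deactivated silica. Every intermediate with an sp3 C3 (or sp3 C1) is racemic, and that centre disappears in step 5.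

**Step 1**
Reactants: 1 (Z)-1-methoxybut-1-en-3-yne; 2 ethyl glyoxylate
Product: 4 ethyl (5Z)-2-hydroxy-6-methoxyhex-5-en-3-ynoate (racemic), via lithium acetylide 3 (not isolated)
Conditions: n-BuLi (1.0 equiv), THF, −78 °C; then monomeric 2 (1.2 equiv), −78 °C; sat. aq NH4Cl at −78 °C
Reagents that add atoms: none
Why: This is the 1,2-addition of a lithium acetylide to an aldehyde, in which one equivalent of base at −78 °C removes only the alkyne C–H, the formyl group of 2 is far more electrophilic than its ester, and the new carbinol centre (future C3 of ring A) forms racemic, which is harmless because it becomes sp2 in step 5.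

**Step 2**
Reactants: 4 ethyl (5Z)-2-hydroxy-6-methoxyhex-5-en-3-ynoate; 5 2,4-dibromophenol
Product: 6 ethyl (5Z)-2-(2,4-dibromophenoxy)-6-methoxyhex-5-en-3-ynoate (racemic)
Conditions: PPh3 (1.3 equiv), DIAD (1.3 equiv), THF, 0 °C → rt
Reagents that add atoms: none
Why: In this Mitsunobu etherification 5 (pKa near 8) readily protonates the PPh3–DIAD betaine and its phenoxide displaces the oxyphosphonium group in an SN2 reaction accelerated by the flanking ester and alkyne, while the inversion is irrelevant on racemic material and the nearly neutral medium spares the base-sensitive propargylic C–H and the acid-sensitive enol ether.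

**Step 3**
Reactants: 6 ethyl (5Z)-2-(2,4-dibromophenoxy)-6-methoxyhex-5-en-3-ynoate
Product: 7 ethyl (3Z,5Z)-2-(2,4-dibromophenoxy)-6-methoxyhexa-3,5-dienoate (racemic)
Conditions: H2 (1 atm), Pd/CaCO3 poisoned with Pb(OAc)2 (Lindlar catalyst), quinoline, EtOAc–hexane, 0 °C → rt, stopped after one equivalent of H2
Reagents that add atoms: none
Why: In this Lindlar semi-hydrogenation, syn delivery of one equivalent of H2 to the adsorbed alkyne sets the 3Z alkene (the cis C4=C5 bond of the future ring A), and the lead and quinoline poisoning should keep the catalyst away from the diene, the two aryl C–Br bonds and the allylic C–O bond.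

**Step 4**
Reactants: 7 ethyl (3Z,5Z)-2-(2,4-dibromophenoxy)-6-methoxyhexa-3,5-dienoate
Product: 8 (3Z,5Z)-2-(2,4-dibromophenoxy)-6-methoxyhexa-3,5-dienoic acid (racemic)
Conditions: LiOH·H2O (1.5 equiv), THF–H2O (3:1), 0 °C; cold aq citric acid to pH 4, quick Et2O extraction; used at once
Reagents that add atoms: lithium hydroxide (its oxygen becomes the acid OH), [Li+].[OH-]
Why: In this ester saponification (BAc2) the α-aryloxy group makes the ester carbonyl electrophilic enough to hydrolyse at 0 °C, the carboxylate once formed resists α-deprotonation so the skipped Z,Z-diene should stay in place, and cold acidification only to pH 4 spares the enol ether.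

**Step 5**
Reactants: 8 (3Z,5Z)-2-(2,4-dibromophenoxy)-6-methoxyhexa-3,5-dienoic acid
Product: 13 2-(2,4-dibromophenoxy)-6-methoxyphenol, via mixed carbonic anhydride 9 (not isolated), via aryloxy dienylketene 10 (not isolated), via methoxycyclohexadienone 11 (not isolated), via aryl ethyl carbonate 12 (not isolated)
Conditions: Et3N (6 equiv), ClCO2Et (3 equiv), THF (0.01 M in 8), −10 °C → rt (40 °C if 9 persists); then MeOH, K2CO3, rt, same flask
Reagents that add atoms: none
Why: Ethyl chloroformate converts the triethylammonium salt of 8 into mixed anhydride 9 without any free HCl, and Et3N then removes the C3 proton, which is acidified by the acyl group, the aryloxy oxygen and the diene, with expulsion of ethyl carbonate (E1cB) to give ketene 10. In 10 the C2=C3 ketene bond, the cis C4=C5 bond and the C6=C1 enol ether form a hexatriene whose ends C2 and C1 lie next to each other, and a thermal disrotatory 6π electrocyclization makes the C1–C2 bond and closes the six-membered ring A as dienone 11. Dienone 11 still has a hydrogen on C1, so the amine enolises it to the phenoxide, which the excess chloroformate caps as carbonate 12 before it can consume 9 or 10, and K2CO3 in methanol frees phenol 13 in the same flask. The closest known reaction type is the chloroformate–amine benzannulation of hexa-3,5-dienoic acids, and the same ring closure ends the cyclobutenone and carbene benzannulations and is the thermal reverse of the photochemical opening of cyclohexa-2,4-dienones. The only new stereocentre, C1 of 11, forms racemic and is erased on aromatisation, so neither it nor the geometry of the C6=C1 enol ether matters, and the inward methoxy group of the Z isomer meets only the substituent-free sp carbon C2. The step needs closure to outrun ketene dimerisation, [2+2] addition to an enol ether and capture by ethanol, which is secured by the cis C4=C5 bond from step 3 (a unimolecular closure), by high dilution and by the capping of the phenoxide; oxalyl chloride and trifluoroacetic anhydride are avoided because HCl or trifluoroacetylation would destroy the methoxydiene.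

**Step 6**
Reactants: 13 2-(2,4-dibromophenoxy)-6-methoxyphenol
Product: 14 3,4,5-tribromo-2-(2,4-dibromophenoxy)-6-methoxyphenol (target)
Conditions: Br2 (3.3 equiv), anhydrous AcOH, dark, rt → 45 °C; aq NaHSO3 work-up
Reagents that add atoms: bromine, BrBr
Why: In this electrophilic aromatic bromination C5 is para to the free hydroxyl, C4 is para to the methoxy and ortho to the aryloxy group, and C6 is ortho to the methoxy and para to the aryloxy group, so all three open positions of ring A are oxygen-activated, whereas ring B has only one shared ether oxygen and two deactivating bromines and should not react without a Lewis acid.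

**Compound list**
1 | (Z)-1-methoxybut-1-en-3-yne | CO/C=C\C#C | starting material
2 | ethyl glyoxylate | CCOC(=O)C=O | starting material
3 | lithium (Z)-4-methoxybut-3-en-1-yn-1-ide | CO/C=C\C#C[Li] | intermediate
4 | ethyl (5Z)-2-hydroxy-6-methoxyhex-5-en-3-ynoate (racemic) | CCOC(=O)C(O)C#C/C=C\OC | intermediate
5 | 2,4-dibromophenol | Oc1ccc(Br)cc1Br | starting material
6 | ethyl (5Z)-2-(2,4-dibromophenoxy)-6-methoxyhex-5-en-3-ynoate (racemic) | CCOC(=O)C(Oc1ccc(Br)cc1Br)C#C/C=C\OC | intermediate
7 | ethyl (3Z,5Z)-2-(2,4-dibromophenoxy)-6-methoxyhexa-3,5-dienoate (racemic) | CCOC(=O)C(Oc1ccc(Br)cc1Br)/C=C\C=C/OC | intermediate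
8 | (3Z,5Z)-2-(2,4-dibromophenoxy)-6-methoxyhexa-3,5-dienoic acid (racemic) | CO/C=C\C=C/C(Oc1ccc(Br)cc1Br)C(=O)O | intermediate
9 | (3Z,5Z)-2-(2,4-dibromophenoxy)-6-methoxyhexa-3,5-dienoic ethyl carbonic anhydride (racemic) | CO/C=C\C=C/C(Oc1ccc(Br)cc1Br)C(=O)OC(=O)OCC | intermediate
10 | (3Z,5Z)-2-(2,4-dibromophenoxy)-6-methoxyhexa-1,3,5-trien-1-one | CO/C=C\C=C/C(Oc1ccc(Br)cc1Br)=C=O | intermediate
11 | 2-(2,4-dibromophenoxy)-6-methoxycyclohexa-2,4-dien-1-one (racemic) | COC1C=CC=C(Oc2ccc(Br)cc2Br)C1=O | intermediate
12 | 2-(2,4-dibromophenoxy)-6-methoxyphenyl ethyl carbonate | CCOC(=O)Oc1c(OC)cccc1Oc1ccc(Br)cc1Br | intermediate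
13 | 2-(2,4-dibromophenoxy)-6-methoxyphenol | COc1cccc(Oc2ccc(Br)cc2Br)c1O | intermediate
14 | 3,4,5-tribromo-2-(2,4-dibromophenoxy)-6-methoxyphenol | COc1c(O)c(Oc2ccc(Br)cc2Br)c(Br)c(Br)c1Br | target

Total step count: 6. Longest linear sequence: 6 steps (1 → 4 → 6 → 7 → 8 → 13 → 14).

**Steps most likely to fail**

Step 5.
- What may go wrong: ethanol, phenoxide or a second ketene may capture the ketene faster than the ring closes. The cis C4=C5 geometry may also be lost at the enolate stage, after which closure is impossible.
- Fallback: ring A is not built but bought. Starting from 5, a Chan–Lam coupling is run with commercial 2,3-dimethoxyphenylboronic acid (COc1cccc(B(O)O)c1OC). The conditions are Cu(OAc)2, pyridine, 4 Å molecular sieves, CH2Cl2, air and rt, and they leave aryl bromides alone. This should give 1-(2,4-dibromophenoxy)-2,3-dimethoxybenzene F1.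
- BCl3 (CH2Cl2, −78 → 0 °C) then selectively cleaves the central methoxy group. That group is twisted out of the ring plane and binds boron together with a neighbouring oxygen. The route is rejoined at 13.

Step 4.
- What may go wrong: the double bonds may drift into conjugation with the ester, or the cis C4=C5 bond may be lost, through the extended enolate. The enol ether may also hydrolyse during acidification and handling of the free acid.
- Fallback: water and acid are avoided altogether. Starting from 7, anhydrous nucleophilic ester cleavage with KOSiMe3 (Et2O–THF, rt) should precipitate potassium (3Z,5Z)-2-(2,4-dibromophenoxy)-6-methoxyhexa-3,5-dienoate F2.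
- The salt is dried and treated directly with ClCO2Et and Et3N in dilute THF. The free acid is bypassed and the route is rejoined at 9.

Step 3.
- What may go wrong: the diene may be over-reduced, an aryl C–Br bond or the propargylic or allylic C–O bond may undergo hydrogenolysis, or the cis selectivity may be incomplete.
- Fallback: the alkyne is reduced before ring B is attached, and without palladium or H2. Starting from 4, zinc dust activated with Cu(OAc)2 and AgNO3 (MeOH–H2O, rt) reduces only conjugated alkynes, delivers cis alkenes and stops at the diene. This should give ethyl (3Z,5Z)-2-hydroxy-6-methoxyhexa-3,5-dienoate F3.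
- A Mitsunobu reaction of this alcohol with 5 (PPh3, DIAD, THF, 0 °C) rejoins the route at 7.

**Further compounds**
F1 | step 5 | 1-(2,4-dibromophenoxy)-2,3-dimethoxybenzene | COc1cccc(Oc2ccc(Br)cc2Br)c1OC
F2 | step 4 | potassium (3Z,5Z)-2-(2,4-dibromophenoxy)-6-methoxyhexa-3,5-dienoate | CO/C=C\C=C/C(Oc1ccc(Br)cc1Br)C(=O)[O-].[K+]
F3 | step 3 | ethyl (3Z,5Z)-2-hydroxy-6-methoxyhexa-3,5-dienoate | CCOC(=O)C(O)/C=C\C=C/OC
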